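## Structural features

The target is a 2,3-trans dihydroflavonol 3-O-methyl ether. It is a chroman-4-one in which ring A (C4a to C8a) is fused to the pyranone ring C (O1, C2, C3, C4), and ring B, a 2,3-dihydroxy-4-methoxyphenyl group, sits on C2. Ring A carries hydroxyls at C5 and C6 and a methoxy group at C7, so the acyl-bearing carbon C4a lies between two oxygenated carbons (C5 and C8a) and only C8 bears hydrogen. The two stereocentres are adjacent: C2 (benzylic, bound to O1) and C3 (methoxy-bearing, alpha to the C4 ketone) are both R, which places aryl and methoxy trans and diequatorial. Fragile points are the enolisable C3–H, the O1–C2 benzylic ether (it can open once the ring B oxygens are free, and it is itself hydrogenolysable), beta-elimination across C2–C3, and the oxidation-prone vicinal diphenols on rings A and B. The difficulty is regiochemical as much as stereochemical: an acyl group must be placed on a tetra-oxygenated ring exactly between O1 and the C5 oxygen, and the C2/C3 pair must then survive to the end. The plan uses the fact that O1–C8a and C4–C4a are the ortho bonds of an o-hydroxyaryl ketone next to the C5 oxygen, which is the pattern left when a 3-alkoxybenzyne (aryne bond between C4a and C8a) takes up a carboxylic acid across its acyl C–O bond. Rings A and B share the 2,3-dioxy-4-methoxy pattern, so one aldehyde serves both halves.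

## Logic of the disconnections

28 from 27: the four O–CH2Ph bonds are cut. The free diphenols would be oxidised and would interfere with aryne, boron and Mitsunobu chemistry, so all four phenols are masked with one group that leaves under neutral conditions. The demand on the forward step is that hydrogenolysis spares the cyclic O1–C2 benzylic ether and the C4 ketone.

27 from 25: the O1–C2 bond is cut. Closing ring C last means the base- and fluoride-sensitive chromanone never meets the conditions of the fragment union, and the stereocentres can be set in an open chain. The forward step must invert C2, so 25 carries the syn (2R,3S) pair, and it must avoid elimination across C2–C3.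

25 from 24: the O–Si bond at the C2 oxygen is cut. The benzylic hydroxyl has to be masked during the aryne step, where an alkoxide would add to the aryne. The triisopropylsilyl group is chosen over smaller silyl groups because it must tolerate CsF in hot THF. Its removal must be buffered to avoid retro-aldol cleavage.

24 from 10 and 20: C4–C4a and O1–C8a are cut together. This is the strategic simplification: ring A arrives with its final oxygenation pattern, the ketone and the phenol appear in one operation, and both stereocentres come in ready-made with 20. The forward step needs regioselective addition to the unsymmetrical intermediate 22, acyl transfer in 23 faster than protonation, and survival of the silyl ether and of the alpha centre. Which of the two aryne carbons carries silicon and which the triflate in 10 is immaterial; the isomer chosen is the one reachable from 5.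

10 from 7, 6, 5 and 3: the C–Si and O–S bonds are cut (retro-Brook shift and triflation), then C–Br, then the aryl C–O bond that replaces the formyl carbon. This traces the aryne precursor to the same aldehyde that supplies ring B. The demand is bromination of 5 ortho to the hydroxyl and not ortho to the methoxy group.

20 from 18, 17, 14 and 3: the acyl–N bond, the O–Si bond and then the C2–C3 bond are cut, the last by an auxiliary-controlled glycolate aldol. Both stereocentres are set in one step from an achiral aldehyde. The demand is syn selectivity with the absolute sense supplied by 11, and hydrolysis without epimerisation.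

14 from 11 and 12, and 3 from 1 and 2: N-acylation and double O-benzylation, both from commercial materials.

## Other disconnections considered

Alternative 1: The cut is C4–C4a, made after O1–C2. Aryl iodide A1, in which O1 already carries the C2–C3 unit as a 1-aryl-2-methoxybut-3-enyl ether, would be treated with Pd(OAc)2, a phosphine (zerovalent palladium formed in the flask) and a base. Oxidative addition into C4a–I, 6-exo-trig carbopalladation of the vinyl group and beta-hydride elimination of the C4 hydrogen should give the 4-methylidene flavan A2. Oxidative cleavage of the exocyclic alkene, removal of the C5 methyl group and debenzylation would then follow.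
- In favour: ring A regiochemistry is trivial, because the oxygenation of ring A in A1 is symmetrical about the O1-bearing carbon and both ortho positions are the same when iodine is introduced. The C–C bond forms intramolecularly under nearly neutral conditions with no carbonyl next to C3. The C2–C3 unit could come from one asymmetric gamma-alkoxyallylation of 3.
- Against: A1 requires an intermolecular etherification of a hindered phenol with a secondary, strongly cation-stabilised benzylic alcohol. The palladium hydride released can move the alkene into the ring (C3=C4) and erase C3. The alkene must later be cleaved in the presence of electron-rich rings. The C5 oxygen arrives as a methyl ether that must be cleaved selectively beside three other methoxy groups.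
- Comparison: in step count to the closed skeleton this plan is the equal of the chosen one or slightly better, and it avoids hot fluoride. It adds two corrections after its key step and puts the stereochemical risk on an intermolecular benzylic substitution. The chosen plan installs ring A with its final pattern and the C4 ketone at once and closes the ring intramolecularly.

Alternative 2: The cut is C2–C3 together with a temporary acyl–oxygen bond. The ketene generated from 12 and a tertiary amine would combine with 3 under an O-silylated cinchona alkaloid and LiClO4. The amine-bound enolate adds to the lithium-activated aldehyde and lactonises, a formal [2+2] cycloaddition, to give the cis beta-lactone A3 with the same syn relationship as 20. Opening A3 at the acyl carbon (hydroxide, then silylation, to reach 20) would feed the same ring A union.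
- In favour: both stereocentres are set in one catalytic step without a stoichiometric auxiliary, from the same two building blocks. For the C2–C3 fragment it is the better plan on step economy (two or three operations against four) and on atom economy.
- Against: alkoxyketenes are less well behaved in this cycloaddition than alkylketenes, and the ortho-disubstituted, electron-rich aldehyde is a poor electrophile. A beta-lactone whose C4 carries an ortho/para-oxygenated aryl group ionises readily at C4–O, which opens paths to cis/trans scrambling and to decarboxylation at exactly the benzylic stereocentre.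
- Comparison: this alternative leaves the ring A junction unsolved and would still need the aryne insertion afterwards, so it competes only with steps 6 to 9. The auxiliary aldol is longer but rests on a closed transition-state model that tolerates aromatic aldehydes and alkoxy enolates, and it delivers a bench-stable acid.

Alternative 3: The cut is C4a–C5, so ring A is folded from a linear chain instead of being bought. Pyrone A4 would be opened by Mg(OMe)2 in methanol to its ring-opened ester form, held as a magnesium chelate. The doubly activated methylene (future C4a) then attacks the ester carbon in a Claisen condensation, and aromatisation gives chalcone A5.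
- In favour: the step mirrors chalcone synthase chemistry, is mild, and differentiates the C7 methoxy group from the two free hydroxyls automatically. The acyl group ends up between two oxygens with no regiochemical question; on that point it is the equal of the aryne insertion and better than any aromatic substitution. A4 should be reachable in few steps by acylating a commercial pyrone with a cinnamoyl unit derived from 3.
- Against: A5 has hydrogen at C6, so the C6 hydroxyl would have to be introduced late on a ring where C6 and C8 are electronically alike. C3 carries no oxygen and neither stereocentre exists yet, so an asymmetric oxidation, a cyclisation and a selective O-methylation at C3 would still follow.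
- Comparison: as a ring construction it is shorter and more elegant for 5,7-dioxygenated flavonoids. For this 5,6,7-trioxygenated 3-methoxy target it postpones the two hardest problems (C6 oxygenation and C2/C3 control), which the chosen plan solves before or at the key step.

Key step: step 10

Assumption: flavanone numbering (O1, C2, C3, C4, C4a, C5 to C8, C8a) is used for the corresponding atoms of all intermediates. The open-chain intermediates carry the syn (2R,3S) pair, because closing O1–C2 with inversion then gives the trans (2R,3R) ring; this syn pair requires the (R)-4-benzyl auxiliary 11, taken as commercial.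

## Route

Step 1
Reactants: 1 2,3-dihydroxy-4-methoxybenzaldehyde; 2 benzyl bromide
Product: 3 2,3-bis(benzyloxy)-4-methoxybenzaldehyde
Conditions: 2 (2.5 equiv), K2CO3, DMF, 60 °C
Reagents that add atoms: none
Why: Williamson ether synthesis; both phenoxides are alkylated in a dipolar aprotic solvent, excess halide and warming overcome the hydrogen-bonded C2 hydroxyl, and the aldehyde is inert.

Step 2
Reactants: 3 2,3-bis(benzyloxy)-4-methoxybenzaldehyde
Product: 5 2,3-bis(benzyloxy)-4-methoxyphenol, via aryl formate 4 (not isolated)
Conditions: mCPBA, CH2Cl2, 0 °C → rt; then K2CO3, MeOH, rt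
Reagents that add atoms: mCPBA, OOC(=O)c1cccc(Cl)c1
Why: Dakin-type oxidation (Baeyer–Villiger reaction of an electron-rich benzaldehyde); the ortho and para alkoxy groups make the aryl group migrate in preference to hydride, and mild methanolysis of formate 4 releases the phenol without touching the benzyl ethers.

Step 3
Reactants: 5 2,3-bis(benzyloxy)-4-methoxyphenol
Product: 6 2,3-bis(benzyloxy)-6-bromo-4-methoxyphenol
Conditions: NBS (1.0 equiv), i-Pr2NH (10 mol %), CH2Cl2, −20 → 0 °C
Reagents that add atoms: N-bromosuccinimide, BrN1C(=O)CCC1=O
Why: Amine-catalysed electrophilic aromatic bromination; the free hydroxyl is the strongest activator and the N-bromoamine is delivered by hydrogen bonding to the only free ortho position (para to the C3 benzyloxy group) in preference to the position next to the methoxy group. One equivalent at low temperature limits over-bromination and quinone formation.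

Step 4
Reactants: 6 2,3-bis(benzyloxy)-6-bromo-4-methoxyphenol
Product: 7 [2,3-bis(benzyloxy)-6-bromo-4-methoxyphenoxy]trimethylsilane
Conditions: HMDS, THF, 65 °C; evaporate, use crude
Reagents that add atoms: hexamethyldisilazane, C[Si](C)(C)N[Si](C)(C)C
Why: O-silylation of a phenol by HMDS, driven by loss of NH3; the volatile by-product lets the moisture-sensitive silyl ether be used after evaporation.

Step 5
Reactants: 7 [2,3-bis(benzyloxy)-6-bromo-4-methoxyphenoxy]trimethylsilane
Product: 10 2,3-bis(benzyloxy)-4-methoxy-6-(trimethylsilyl)phenyl trifluoromethanesulfonate, via aryllithium 8 (not isolated), via lithium phenoxide 9 (not isolated)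
Conditions: n-BuLi, THF, −78 °C; then Tf2O, −78 → 0 °C
Reagents that add atoms: trifluoromethanesulfonic anhydride, O=S(=O)(OS(=O)(=O)C(F)(F)F)C(F)(F)F
Why: Bromine–lithium exchange is faster at −78 °C than deprotonation of the benzylic ethers; aryllithium 8 undergoes a 1,3 oxygen-to-carbon silyl shift (retro-Brook rearrangement) driven by formation of phenoxide 9, which Tf2O then sulfonylates on oxygen.

Step 6
Reactants: 11 (R)-4-benzyloxazolidin-2-one; 12 methoxyacetyl chloride
Product: 14 (R)-4-benzyl-3-(2-methoxyacetyl)oxazolidin-2-one, via N-lithio oxazolidinone 13 (not isolated)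
Conditions: n-BuLi, THF, −78 °C; then 12, −78 → 0 °C
Reagents that add atoms: none
Why: N-acylation of the lithiated oxazolidinone with an acid chloride, the standard loading of the auxiliary; the low temperature suppresses ketene formation from the alkoxyacetyl chloride.

Step 7
Reactants: 14 (R)-4-benzyl-3-(2-methoxyacetyl)oxazolidin-2-one; 3 2,3-bis(benzyloxy)-4-methoxybenzaldehyde
Product: 17 (R)-4-benzyl-3-[(2R,3S)-3-[2,3-bis(benzyloxy)-4-methoxyphenyl]-3-hydroxy-2-methoxypropanoyl]oxazolidin-2-one, via boron enolate 15 (not isolated), via boron aldolate 16 (not isolated)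
Conditions: Bu2BOTf, Et3N, CH2Cl2, −78 → 0 °C; then 3, −78 → 0 °C; pH 7 buffer, MeOH, 30% H2O2, 0 °C
Reagents that add atoms: none
Why: Evans syn aldol of a glycolate imide; Bu2BOTf/Et3N give the Z-boron enolate 15, which adds through a closed chair (Zimmerman–Traxler) transition state with the oxazolidinone carbonyl turned away from the enolate oxygen, so the aldehyde meets the face opposite the benzyl group of the (R)-auxiliary. This sets the syn (2R,3S) pair: C3 of the target in its final R configuration, and the C2 carbinol in the configuration that step 12 inverts.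

Step 8
Reactants: 17 (R)-4-benzyl-3-[(2R,3S)-3-[2,3-bis(benzyloxy)-4-methoxyphenyl]-3-hydroxy-2-methoxypropanoyl]oxazolidin-2-one
Product: 18 (R)-4-benzyl-3-[(2R,3S)-3-[2,3-bis(benzyloxy)-4-methoxyphenyl]-2-methoxy-3-(triisopropylsilyloxy)propanoyl]oxazolidin-2-one
Conditions: TIPSOTf, 2,6-lutidine, CH2Cl2, 0 °C → rt
Reagents that add atoms: triisopropylsilyl trifluoromethanesulfonate, CC(C)[Si](OS(=O)(=O)C(F)(F)F)(C(C)C)C(C)C
Why: Silylation of a hindered secondary benzylic alcohol with a silyl triflate and a non-nucleophilic base; the bulky silyl group must survive CsF in hot THF in step 10 and keep the benzylic oxygen from adding to the aryne.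

Step 9
Reactants: 18 (R)-4-benzyl-3-[(2R,3S)-3-[2,3-bis(benzyloxy)-4-methoxyphenyl]-2-methoxy-3-(triisopropylsilyloxy)propanoyl]oxazolidin-2-one
Product: 20 (2R,3S)-3-[2,3-bis(benzyloxy)-4-methoxyphenyl]-2-methoxy-3-(triisopropylsilyloxy)propanoic acid, via lithium peroxycarboxylate 19 (not isolated)
Conditions: LiOH, 30% H2O2, THF/H2O (3:1), 0 °C; aq. Na2SO3; 1 M HCl to pH 3
Reagents that add atoms: hydrogen peroxide (as LiOOH), OO
Why: Hydroperoxide cleavage of the N-acyl oxazolidinone; the alpha-effect nucleophile attacks the exocyclic carbonyl selectively, sulfite reduces percarboxylate 19, and at 0 °C the alpha stereocentre and the silyl ether are not affected. Auxiliary 11 is recovered.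

Step 10
Reactants: 10 2,3-bis(benzyloxy)-4-methoxy-6-(trimethylsilyl)phenyl trifluoromethanesulfonate; 20 (2R,3S)-3-[2,3-bis(benzyloxy)-4-methoxyphenyl]-2-methoxy-3-(triisopropylsilyloxy)propanoic acid
Product: 24 (2R,3S)-1-[2,3-bis(benzyloxy)-6-hydroxy-4-methoxyphenyl]-3-[2,3-bis(benzyloxy)-4-methoxyphenyl]-2-methoxy-3-(triisopropylsilyloxy)propan-1-one, via cesium carboxylate 21 (not isolated), via aryne 22 (not isolated), via aryl ester carbanion 23 (not isolated)
Conditions: 20 (1.0 equiv), 10 (1.5 equiv), CsF (4 equiv), THF, 125 °C, sealed tube
Reagents that add atoms: none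
Why: Fluoride attacks silicon of 10 and the triflate leaves, releasing aryne 22 (aryne bond C4a–C8a) at low stationary concentration while the acid is present as carboxylate 21. The carboxylate oxygen adds to C8a, and carbanion 23 at C4a, held next to the ester carbonyl, attacks the acyl carbon through a four-membered transition structure; collapse breaks the acyl C–O bond and leaves the C8a phenoxide ortho to the new C4 ketone, so O1–C8a and C4–C4a form in one operation (an anionic-Fries-like oxygen-to-carbon acyl shift). The closest known reaction type is the fluoride-induced insertion of arynes from 2-(trimethylsilyl)aryl triflates into the C–O bond of carboxylic acids, which gives o-hydroxyaryl ketones in hot THF. No ring is closed, so no closure mode applies, and no stereocentre is created; the C2 and C3 centres of 20 are carried over, protected from enolisation by the carboxylate before the shift and by the chelated phenoxide after it. The selectivity needed is regiochemical: the inductively withdrawing C5 benzyloxy group, which also distorts the aryne so that C8a is the more electrophilic terminus, sends the oxygen nucleophile to the remote carbon C8a and places the negative charge at C4a beside the C–O dipole. The second requirement is that the carbanion chooses acyl transfer over protonation; the aprotic medium, the high temperature and the adjacent ester carbonyl favour the shift. The silyl ether keeps the benzylic oxygen out of the reaction, and 20 is the limiting component.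

Step 11
Reactants: 24 (2R,3S)-1-[2,3-bis(benzyloxy)-6-hydroxy-4-methoxyphenyl]-3-[2,3-bis(benzyloxy)-4-methoxyphenyl]-2-methoxy-3-(triisopropylsilyloxy)propan-1-one
Product: 25 (2R,3S)-1-[2,3-bis(benzyloxy)-6-hydroxy-4-methoxyphenyl]-3-[2,3-bis(benzyloxy)-4-methoxyphenyl]-3-hydroxy-2-methoxypropan-1-one
Conditions: HF·pyridine, pyridine, THF, 0 °C → rt
Reagents that add atoms: none
Why: Buffered fluoride cleavage of the silyl ether; HF·pyridine with added pyridine is not basic enough for retro-aldol cleavage or beta-elimination of the beta-hydroxy ketone and not acidic enough to ionise the electron-rich benzylic alcohol.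

Step 12
Reactants: 25 (2R,3S)-1-[2,3-bis(benzyloxy)-6-hydroxy-4-methoxyphenyl]-3-[2,3-bis(benzyloxy)-4-methoxyphenyl]-3-hydroxy-2-methoxypropan-1-one
Product: 27 (2R,3R)-5,6-bis(benzyloxy)-2-[2,3-bis(benzyloxy)-4-methoxyphenyl]-3,7-dimethoxychroman-4-one, via oxyphosphonium phenoxide 26 (not isolated)
Conditions: PPh3, DIAD, THF, 0 °C → rt
Reagents that add atoms: none
Why: Intramolecular Mitsunobu etherification; the hydrogen-bonded phenol (O1) is acidic enough to protonate the betaine, the benzylic hydroxyl becomes the oxyphosphonium leaving group in 26, and 6-exo-tet displacement by the phenoxide forms O1–C2 with inversion. The syn (2R,3S) open chain thus becomes the 2,3-trans (2R,3R) ring with both substituents equatorial, and C3 is not touched.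

Step 13
Reactants: 27 (2R,3R)-5,6-bis(benzyloxy)-2-[2,3-bis(benzyloxy)-4-methoxyphenyl]-3,7-dimethoxychroman-4-one
Product: 28 (2R,3R)-2-(2,3-dihydroxy-4-methoxyphenyl)-5,6-dihydroxy-3,7-dimethoxychroman-4-one
Conditions: H2 (1 atm), 10% Pd/C, EtOAc/MeOH, rt
Reagents that add atoms: none
Why: Catalytic hydrogenolysis of four aryl benzyl ethers under neutral conditions; these should cleave much faster than the cyclic O1–C2 benzylic ether or the aryl ketone, and the absence of base avoids ring-opening or epimerisation of the trans dihydroflavonol.

## Compound list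

1 | 2,3-dihydroxy-4-methoxybenzaldehyde | COc1ccc(C=O)c(O)c1O | starting material
2 | benzyl bromide | BrCc1ccccc1 | starting material
3 | 2,3-bis(benzyloxy)-4-methoxybenzaldehyde | COc1ccc(C=O)c(OCc2ccccc2)c1OCc1ccccc1 | intermediate
4 | 2,3-bis(benzyloxy)-4-methoxyphenyl formate | COc1ccc(OC=O)c(OCc2ccccc2)c1OCc1ccccc1 | intermediate (not isolated)
5 | 2,3-bis(benzyloxy)-4-methoxyphenol | COc1ccc(O)c(OCc2ccccc2)c1OCc1ccccc1 | intermediate
6 | 2,3-bis(benzyloxy)-6-bromo-4-methoxyphenol | COc1cc(Br)c(O)c(OCc2ccccc2)c1OCc1ccccc1 | intermediate
7 | [2,3-bis(benzyloxy)-6-bromo-4-methoxyphenoxy]trimethylsilane | COc1cc(Br)c(O[Si](C)(C)C)c(OCc2ccccc2)c1OCc1ccccc1 | intermediate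
8 | [3,4-bis(benzyloxy)-5-methoxy-2-(trimethylsilyloxy)phenyl]lithium | [Li]c1cc(OC)c(OCc2ccccc2)c(OCc2ccccc2)c1O[Si](C)(C)C | intermediate (not isolated)
9 | lithium 2,3-bis(benzyloxy)-4-methoxy-6-(trimethylsilyl)phenolate | COc1cc([Si](C)(C)C)c([O-])c(OCc2ccccc2)c1OCc1ccccc1.[Li+] | intermediate (not isolated)
10 | 2,3-bis(benzyloxy)-4-methoxy-6-(trimethylsilyl)phenyl trifluoromethanesulfonate | COc1cc([Si](C)(C)C)c(OS(=O)(=O)C(F)(F)F)c(OCc2ccccc2)c1OCc1ccccc1 | intermediate
11 | (R)-4-benzyloxazolidin-2-one | O=C1N[C@H](Cc2ccccc2)CO1 | starting material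
12 | methoxyacetyl chloride | COCC(Cl)=O | starting material
13 | N-lithio-(R)-4-benzyloxazolidin-2-one | [Li+].O=C1[N-][C@H](Cc2ccccc2)CO1 | intermediate (not isolated)
14 | (R)-4-benzyl-3-(2-methoxyacetyl)oxazolidin-2-one | COCC(=O)N1[C@H](Cc2ccccc2)COC1=O | intermediate
15 | dibutylboron (Z)-enolate of 14 (methoxy cis to O–B) | CO/C=C(\OB(CCCC)CCCC)N1[C@H](Cc2ccccc2)COC1=O | intermediate (not isolated)
16 | (R)-4-benzyl-3-[(2R,3S)-3-[2,3-bis(benzyloxy)-4-methoxyphenyl]-3-(dibutylboryloxy)-2-methoxypropanoyl]oxazolidin-2-one | COc1ccc([C@H](OB(CCCC)CCCC)[C@@H](OC)C(=O)N2[C@H](Cc3ccccc3)COC2=O)c(OCc2ccccc2)c1OCc1ccccc1 | intermediate (not isolated)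
17 | (R)-4-benzyl-3-[(2R,3S)-3-[2,3-bis(benzyloxy)-4-methoxyphenyl]-3-hydroxy-2-methoxypropanoyl]oxazolidin-2-one | COc1ccc([C@H](O)[C@@H](OC)C(=O)N2[C@H](Cc3ccccc3)COC2=O)c(OCc2ccccc2)c1OCc1ccccc1 | intermediate
18 | (R)-4-benzyl-3-[(2R,3S)-3-[2,3-bis(benzyloxy)-4-methoxyphenyl]-2-methoxy-3-(triisopropylsilyloxy)propanoyl]oxazolidin-2-one | COc1ccc([C@H](O[Si](C(C)C)(C(C)C)C(C)C)[C@@H](OC)C(=O)N2[C@H](Cc3ccccc3)COC2=O)c(OCc2ccccc2)c1OCc1ccccc1 | intermediate
19 | lithium (2R,3S)-3-[2,3-bis(benzyloxy)-4-methoxyphenyl]-2-methoxy-3-(triisopropylsilyloxy)propaneperoxoate | COc1ccc([C@H](O[Si](C(C)C)(C(C)C)C(C)C)[C@@H](OC)C(=O)O[O-])c(OCc2ccccc2)c1OCc1ccccc1.[Li+] | intermediate (not isolated)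
20 | (2R,3S)-3-[2,3-bis(benzyloxy)-4-methoxyphenyl]-2-methoxy-3-(triisopropylsilyloxy)propanoic acid | COc1ccc([C@H](O[Si](C(C)C)(C(C)C)C(C)C)[C@@H](OC)C(=O)O)c(OCc2ccccc2)c1OCc1ccccc1 | intermediate
21 | cesium (2R,3S)-3-[2,3-bis(benzyloxy)-4-methoxyphenyl]-2-methoxy-3-(triisopropylsilyloxy)propanoate | COc1ccc([C@H](O[Si](C(C)C)(C(C)C)C(C)C)[C@@H](OC)C(=O)[O-])c(OCc2ccccc2)c1OCc1ccccc1.[Cs+] | intermediate (not isolated)
22 | 3,4-bis(benzyloxy)-5-methoxybenzyne (1,2-didehydro-3,4-bis(benzyloxy)-5-methoxybenzene) | COC1=CC#CC(OCc2ccccc2)=C1OCc1ccccc1 | intermediate (not isolated)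
23 | {2,3-bis(benzyloxy)-4-methoxy-6-[(2R,3S)-3-[2,3-bis(benzyloxy)-4-methoxyphenyl]-2-methoxy-3-(triisopropylsilyloxy)propanoyloxy]phenyl}cesium | COc1cc(OC(=O)[C@H](OC)[C@@H](O[Si](C(C)C)(C(C)C)C(C)C)c2ccc(OC)c(OCc3ccccc3)c2OCc2ccccc2)c([Cs])c(OCc2ccccc2)c1OCc1ccccc1 | intermediate (not isolated)
24 | (2R,3S)-1-[2,3-bis(benzyloxy)-6-hydroxy-4-methoxyphenyl]-3-[2,3-bis(benzyloxy)-4-methoxyphenyl]-2-methoxy-3-(triisopropylsilyloxy)propan-1-one | COc1ccc([C@H](O[Si](C(C)C)(C(C)C)C(C)C)[C@@H](OC)C(=O)c2c(O)cc(OC)c(OCc3ccccc3)c2OCc2ccccc2)c(OCc2ccccc2)c1OCc1ccccc1 | intermediate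
25 | (2R,3S)-1-[2,3-bis(benzyloxy)-6-hydroxy-4-methoxyphenyl]-3-[2,3-bis(benzyloxy)-4-methoxyphenyl]-3-hydroxy-2-methoxypropan-1-one | COc1ccc([C@H](O)[C@@H](OC)C(=O)c2c(O)cc(OC)c(OCc3ccccc3)c2OCc2ccccc2)c(OCc2ccccc2)c1OCc1ccccc1 | intermediate
26 | zwitterion of 25 in which the benzylic oxygen carries a triphenylphosphonium group and the ring A hydroxyl is a phenoxide, configuration as in 25 | COc1ccc([C@H](O[P+](c2ccccc2)(c2ccccc2)c2ccccc2)[C@@H](OC)C(=O)c2c([O-])cc(OC)c(OCc3ccccc3)c2OCc2ccccc2)c(OCc2ccccc2)c1OCc1ccccc1 | intermediate (not isolated)
27 | (2R,3R)-5,6-bis(benzyloxy)-2-[2,3-bis(benzyloxy)-4-methoxyphenyl]-3,7-dimethoxychroman-4-one (2,3-trans) | COc1ccc([C@H]2Oc3cc(OC)c(OCc4ccccc4)c(OCc4ccccc4)c3C(=O)[C@@H]2OC)c(OCc2ccccc2)c1OCc1ccccc1 | intermediate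
28 | (2R,3R)-2-(2,3-dihydroxy-4-methoxyphenyl)-5,6-dihydroxy-3,7-dimethoxychroman-4-one (2,3-trans) | COc1ccc([C@H]2Oc3cc(OC)c(O)c(O)c3C(=O)[C@@H]2OC)c(O)c1O | target

## Step count and least certain steps

Total: 13 steps. Longest linear sequence: 9 steps (steps 1, 2, 3, 4, 5, 10, 11, 12, 13). The acid branch (steps 6 to 9) joins at step 10.

**Step 10 (key step).**
- What may go wrong: protonation of the aryl carbanion before the acyl shift, leaving only O-arylation, because the acyl group is bulky and HF equivalents are present. A second O-arylation of the product phenoxide by excess aryne. Loss of the silyl group, epimerisation at C3 or beta-elimination under fluoride at 125 °C.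
- Fallback (sets out from 20, returns at 28): ring A is brought in as an aryllithium whose regiochemistry is fixed by symmetry, and C4–C4a is made by a Weinreb ketone synthesis.
  - Commercial syringaldehyde (4-hydroxy-3,5-dimethoxybenzaldehyde) would be benzylated with 2 to 4-(benzyloxy)-3,5-dimethoxybenzaldehyde F1.
  - Oxidation as in step 2 gives 4-(benzyloxy)-3,5-dimethoxyphenol F2.
  - Monobromination with NBS at either of the two equivalent ortho positions gives 4-(benzyloxy)-2-bromo-3,5-dimethoxyphenol F3.
  - Acid 20 would be coupled with MeNHOMe·HCl (EDC·HCl, HOBt, i-Pr2NEt) to (2R,3S)-3-[2,3-bis(benzyloxy)-4-methoxyphenyl]-N,2-dimethoxy-N-methyl-3-(triisopropylsilyloxy)propanamide F4.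
  - Deprotonation of F3 (NaH), bromine–lithium exchange (t-BuLi, THF, −78 °C) and addition to F4 should give (2R,3S)-1-[3-(benzyloxy)-6-hydroxy-2,4-dimethoxyphenyl]-3-[2,3-bis(benzyloxy)-4-methoxyphenyl]-2-methoxy-3-(triisopropylsilyloxy)propan-1-one F5, the C5-methoxy analogue of 24.
  - HF·pyridine as in step 11 gives (2R,3S)-1-[3-(benzyloxy)-6-hydroxy-2,4-dimethoxyphenyl]-3-[2,3-bis(benzyloxy)-4-methoxyphenyl]-3-hydroxy-2-methoxypropan-1-one F6.
  - Mitsunobu closure as in step 12 gives (2R,3R)-6-(benzyloxy)-2-[2,3-bis(benzyloxy)-4-methoxyphenyl]-3,5,7-trimethoxychroman-4-one F7.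
  - BCl3 with pentamethylbenzene (CH2Cl2, −78 → 0 °C) should remove the three benzyl groups and, by chelation to the C4 carbonyl, the C5 methyl group, to reach 28.

**Step 3.**
- What may go wrong: poor site selectivity (attack next to the methoxy group instead of next to the hydroxyl), over-bromination, or oxidation of the electron-rich phenol to a quinone, since both free positions are activated by two oxygens.
- Fallback (sets out from 5, returns at 10): directed ortho-metalation replaces electrophilic substitution.
  - 5 with isopropyl isocyanate (Et3N, CH2Cl2) gives 2,3-bis(benzyloxy)-4-methoxyphenyl N-isopropylcarbamate F8.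
  - N-silylation in the flask (TBSOTf, TMEDA), ortho-lithiation with n-BuLi/TMEDA at −78 °C (only one position is ortho to the carbamate) and TMSCl quench give, after acidic work-up, 2,3-bis(benzyloxy)-4-methoxy-6-(trimethylsilyl)phenyl N-isopropylcarbamate F9.
  - Et2NH/DBU in MeCN cleaves the carbamate to 2,3-bis(benzyloxy)-4-methoxy-6-(trimethylsilyl)phenol F10, which is triflated in the same flask with PhNTf2 to give 10.

**Step 12.**
- What may go wrong: elimination across C2–C3 to an alpha-methoxy enone, because the alpha hydrogen is acidic, and ionisation of the very electron-rich benzylic oxyphosphonium, which would erode the stereospecificity of the displacement.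
- Fallback (sets out from 25, returns at 27): the ionisation is used deliberately. Catalytic camphorsulfonic acid in CH2Cl2 at 0 °C should generate the benzylic cation stabilised by the para-methoxy and ortho-benzyloxy groups; capture by the ring A hydroxyl under control of the untouched C3 centre should favour the diequatorial trans ring. Any cis isomer would have to be separated. No new compound is made (F0).

**Step 13.**
- What may go wrong: over-reduction, namely hydrogenolysis of the O1–C2 benzylic bond with ring-opening or reduction of the C4 ketone, or incomplete cleavage of the hindered ethers, because the C2 ether is itself benzylic.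
- Fallback (sets out from 27, returns at 28): Lewis-acid debenzylation with BCl3 and pentamethylbenzene as cation scavenger in CH2Cl2 at −78 °C, which involves no reduction and should spare the three methyl ethers at that temperature. No new compound is made (F0).

## Further compounds

F1 | step 10 | 4-(benzyloxy)-3,5-dimethoxybenzaldehyde | COc1cc(C=O)cc(OC)c1OCc1ccccc1
F2 | step 10 | 4-(benzyloxy)-3,5-dimethoxyphenol | COc1cc(O)cc(OC)c1OCc1ccccc1
F3 | step 10 | 4-(benzyloxy)-2-bromo-3,5-dimethoxyphenol | COc1cc(O)c(Br)c(OC)c1OCc1ccccc1
F4 | step 10 | (2R,3S)-3-[2,3-bis(benzyloxy)-4-methoxyphenyl]-N,2-dimethoxy-N-methyl-3-(triisopropylsilyloxy)propanamide | COc1ccc([C@H](O[Si](C(C)C)(C(C)C)C(C)C)[C@@H](OC)C(=O)N(C)OC)c(OCc2ccccc2)c1OCc1ccccc1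
F5 | step 10 | (2R,3S)-1-[3-(benzyloxy)-6-hydroxy-2,4-dimethoxyphenyl]-3-[2,3-bis(benzyloxy)-4-methoxyphenyl]-2-methoxy-3-(triisopropylsilyloxy)propan-1-one | COc1ccc([C@H](O[Si](C(C)C)(C(C)C)C(C)C)[C@@H](OC)C(=O)c2c(O)cc(OC)c(OCc3ccccc3)c2OC)c(OCc2ccccc2)c1OCc1ccccc1
F6 | step 10 | (2R,3S)-1-[3-(benzyloxy)-6-hydroxy-2,4-dimethoxyphenyl]-3-[2,3-bis(benzyloxy)-4-methoxyphenyl]-3-hydroxy-2-methoxypropan-1-one | COc1ccc([C@H](O)[C@@H](OC)C(=O)c2c(O)cc(OC)c(OCc3ccccc3)c2OC)c(OCc2ccccc2)c1OCc1ccccc1
F7 | step 10 | (2R,3R)-6-(benzyloxy)-2-[2,3-bis(benzyloxy)-4-methoxyphenyl]-3,5,7-trimethoxychroman-4-one | COc1ccc([C@H]2Oc3cc(OC)c(OCc4ccccc4)c(OC)c3C(=O)[C@@H]2OC)c(OCc2ccccc2)c1OCc1ccccc1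
F8 | step 3 | 2,3-bis(benzyloxy)-4-methoxyphenyl N-isopropylcarbamate | COc1ccc(OC(=O)NC(C)C)c(OCc2ccccc2)c1OCc1ccccc1
F9 | step 3 | 2,3-bis(benzyloxy)-4-methoxy-6-(trimethylsilyl)phenyl N-isopropylcarbamate | COc1cc([Si](C)(C)C)c(OC(=O)NC(C)C)c(OCc2ccccc2)c1OCc1ccccc1
F10 | step 3 | 2,3-bis(benzyloxy)-4-methoxy-6-(trimethylsilyl)phenol | COc1cc([Si](C)(C)C)c(O)c(OCc2ccccc2)c1OCc1ccccc1
F0 | step 12 | none | none
F0 | step 13 | none | none
A1 | alternative 1 | 2-(benzyloxy)-5-{[(1R,2S)-1-[2,3-bis(benzyloxy)-4-methoxyphenyl]-2-methoxybut-3-en-1-yl]oxy}-4-iodo-1,3-dimethoxybenzene | COc1ccc([C@@H](Oc2cc(OC)c(OCc3ccccc3)c(OC)c2I)[C@@H](OC)C=C)c(OCc2ccccc2)c1OCc1ccccc1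
A2 | alternative 1 | (2R,3S)-6-(benzyloxy)-2-[2,3-bis(benzyloxy)-4-methoxyphenyl]-3,5,7-trimethoxy-4-methylidenechromane (2,3-trans) | COc1ccc([C@H]2Oc3cc(OC)c(OCc4ccccc4)c(OC)c3C(=C)[C@@H]2OC)c(OCc2ccccc2)c1OCc1ccccc1
A3 | alternative 2 | (3R,4S)-4-[2,3-bis(benzyloxy)-4-methoxyphenyl]-3-methoxyoxetan-2-one | COc1ccc([C@@H]2OC(=O)[C@@H]2OC)c(OCc2ccccc2)c1OCc1ccccc1
A4 | alternative 3 | 6-{(E)-4-[2,3-bis(benzyloxy)-4-methoxyphenyl]-2-oxobut-3-en-1-yl}-4-methoxy-2H-pyran-2-one | COC1=CC(=O)OC(CC(=O)/C=C/c2ccc(OC)c(OCc3ccccc3)c2OCc2ccccc2)=C1
A5 | alternative 3 | (E)-3-[2,3-bis(benzyloxy)-4-methoxyphenyl]-1-(2,6-dihydroxy-4-methoxyphenyl)prop-2-en-1-one | COc1cc(O)c(C(=O)/C=C/c2ccc(OC)c(OCc3ccccc3)c2OCc2ccccc2)c(O)c1
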